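**Plan**

1. Retrosynthesis: the acetate and the lactone C–O bond are opened to amide acid 25. An Ireland–Claisen retron then cuts the bond between butenyl C2 and lactone C3, which also accounts for the exocyclic methylene. The hydrindane is cut in its six-membered ring at C3a–C4 and C6–C7.
2. Enabling feature: C3a and C7 are both bonded to the quaternary carbon C7a. As an enol triflate carbon and a formyl carbon on C7a they form a 1,3-bis-electrophile that matches the α,α'-bis-nucleophile 3-methylbutan-2-one (C4–C5–C6). Its two isopropyl methyls become the gem-dimethyl group and its carbonyl at C5 is a temporary activator.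
3. Forward order: the five-membered ring is functionalised first (three-component coupling on 2-methylcyclopent-2-enone), then the six-membered ring is closed by the annulation. The C5 oxygen is removed and the ring alkenes are hydrogenated, then the chain is built (aldol/dehydration, reduction, esterification, Claisen) and the lactone closes last.
4. Stereochemistry: C1 comes from a catalytic asymmetric Mukaiyama–Michael addition and C7a from alkylation anti to the C1 substituent. C3a comes from α-face hydrogenation (trans ring fusion). The two side-chain centres come from a chair Ireland–Claisen rearrangement steered by the hydrindane.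

Key step: step 5

Locants in the text use indene numbering for the bicycle (C1 carries the chain, C3a is the ring-fusion CH, C4 the gem-dimethyl carbon, C7a the angular carbon).
In step 2 whichever enantiomer of the oxazaborolidinium catalyst delivers the (1R) adduct 6 is used.

**Route**

Step 1
Reactants: 1 3-methylbutan-2-one
Product: 2 trimethyl[(3-methylbut-2-en-2-yl)oxy]silane
Conditions: TMSCl, NaI, Et3N, MeCN, 25 °C; fractional distillation
Reagents that add atoms: chlorotrimethylsilane, C[Si](C)(C)Cl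
Why: Silyl enol ether formation under equilibrating conditions (iodotrimethylsilane made in the flask, amine base) should favour the tetrasubstituted enol silane, and distillation should remove the minor terminal isomer.

Step 2
Reactants: 3 2-methylcyclopent-2-en-1-one; 4 tert-butyl[(1-methoxyethenyl)oxy]dimethylsilane; 5 trimethoxymethane
Product: 7 methyl 2-[(1R,2S)-2-(dimethoxymethyl)-2-methyl-3-oxocyclopentyl]acetate, via enol silane 6 (not isolated)
Conditions: 3,3-diphenyl-1-(2-methylphenyl)tetrahydropyrrolo[1,2-c][1,3,2]oxazaborole·HNTf2 (20 mol %, of the handedness that delivers 6), Ph3PO (25 mol %), toluene, −20 °C; then HC(OMe)3, TMSOTf (10 mol %), CH2Cl2, −78 °C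
Reagents that add atoms: none
Why: A catalytic enantioselective Mukaiyama–Michael addition (the chiral oxazaborolidinium Lewis acid shields one face of the bound enone and sets C1) gives the regiodefined enol silane 6, and its Mukaiyama-type alkylation by the dimethoxycarbenium ion should occur anti to the C1 substituent, so that the new quaternary carbon carries its methyl group cis to the acetate chain.

Step 3
Reactants: 7 methyl 2-[(1R,2S)-2-(dimethoxymethyl)-2-methyl-3-oxocyclopentyl]acetate
Product: 8 methyl 2-[(1R,2R)-2-(dimethoxymethyl)-2-methyl-3-{[(trifluoromethyl)sulfonyl]oxy}cyclopent-3-en-1-yl]acetate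
Conditions: KHMDS, THF, −78 °C; PhNTf2, −78 → 0 °C
Reagents that add atoms: N-phenylbis(trifluoromethanesulfonimide), O=S(=O)(N(c1ccccc1)S(=O)(=O)C(F)(F)F)C(F)(F)F
Why: Enol triflate formation through the kinetic potassium enolate can only go toward the CH2 side because the other α-carbon is quaternary, and the ketone is deprotonated in preference to the less acidic ester.

Step 4
Reactants: 8 methyl 2-[(1R,2R)-2-(dimethoxymethyl)-2-methyl-3-{[(trifluoromethyl)sulfonyl]oxy}cyclopent-3-en-1-yl]acetate
Product: 9 methyl 2-[(1R,2R)-2-formyl-2-methyl-3-{[(trifluoromethyl)sulfonyl]oxy}cyclopent-3-en-1-yl]acetate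
Conditions: TFA, H2O, CH2Cl2, 0 → 23 °C
Reagents that add atoms: water, O
Why: Acid-catalysed acetal hydrolysis should unmask the non-enolisable neopentyl aldehyde, while the enol triflate and the methyl ester are stable to aqueous acid.

Step 5
Reactants: 9 methyl 2-[(1R,2R)-2-formyl-2-methyl-3-{[(trifluoromethyl)sulfonyl]oxy}cyclopent-3-en-1-yl]acetate; 2 trimethyl[(3-methylbut-2-en-2-yl)oxy]silane
Product: 12 methyl 2-[(1R,7aS)-4,4,7a-trimethyl-5-oxo-2,4,5,7a-tetrahydro-1H-inden-1-yl]acetate, via tin enolate 10 (not isolated), via keto aldehyde 11 (not isolated)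
Conditions: Pd2(dba)3 (2.5 mol %), P(t-Bu)3 (10 mol %), Bu3SnF, CsF, toluene, 85 °C
Reagents that add atoms: none
Why: Proposed new method: fluoride converts 2 into tin enolate 10, zerovalent palladium inserts into the C–OTf bond of 9, transmetalation and C–C reductive elimination at the fully substituted enolate carbon make the C3a–C4 bond and give methyl ketone 11, and the fluoride base then lets its methyl group add to the neighbouring formyl group and lose water, which makes the C6–C7 bond. The closest known reactions are the palladium-catalysed α-arylation/aldol-condensation annulation of 2-halobenzaldehydes with ketones (naphthol synthesis) and the Bu3SnF/CsF-mediated regiocontrolled α-arylation of trimethylsilyl enol ethers that builds quaternary carbons; new here are an enol triflate and a formyl group joined through the sp3 carbon C7a instead of an arene, and a tetrasubstituted enolate. The six-membered ring closes by a 6-(enolendo)-exo-trig aldol addition followed by E1cB dehydration, after the intermolecular coupling. No stereocentre is formed: C1 and C7a come unchanged from 9, and C3a stays trigonal so that its hydrogen can be delivered later from the α-face. The step needs coupling at the tertiary and not the methyl α-carbon and no unproductive crossed aldol; the regiodefined enol silane secures the first, and the second is secured because aldol addition of the hindered tetrasubstituted enolate to the neopentyl aldehyde is reversible and cannot dehydrate, whereas after coupling the methyl group is the only enolisable site and lies in reach of the formyl carbon for a six-membered ring.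

Step 6
Reactants: 12 methyl 2-[(1R,7aS)-4,4,7a-trimethyl-5-oxo-2,4,5,7a-tetrahydro-1H-inden-1-yl]acetate
Product: 13 methyl 2-[(1R,7aS)-4,4,7a-trimethyl-5-{2-[(4-methylphenyl)sulfonyl]hydrazinylidene}-2,4,5,7a-tetrahydro-1H-inden-1-yl]acetate
Conditions: TsNHNH2, AcOH (cat.), EtOH, 70 °C
Reagents that add atoms: 4-methylbenzenesulfonohydrazide, Cc1ccc(cc1)S(=O)(=O)NN
Why: Hydrazone condensation at the conjugated C5 ketone should win over conjugate addition because the β-carbon is neopentyl, and it arms the enone for reductive removal of the temporary oxygen.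

Step 7
Reactants: 13 methyl 2-[(1R,7aS)-4,4,7a-trimethyl-5-{2-[(4-methylphenyl)sulfonyl]hydrazinylidene}-2,4,5,7a-tetrahydro-1H-inden-1-yl]acetate
Product: 14 methyl 2-[(1R,7aR)-4,4,7a-trimethyl-2,4,7,7a-tetrahydro-1H-inden-1-yl]acetate
Conditions: catecholborane, CHCl3, 0 °C; then NaOAc·3H2O, 60 °C
Reagents that add atoms: none
Why: Catecholborane reduction of an α,β-unsaturated tosylhydrazone adds hydride at C5 and, after loss of sulfinate and dinitrogen, delivers hydrogen to C7 with 1,3-transposition of the alkene to C5=C6, which removes the C5 oxygen without touching the ester.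

Step 8
Reactants: 14 methyl 2-[(1R,7aR)-4,4,7a-trimethyl-2,4,7,7a-tetrahydro-1H-inden-1-yl]acetate
Product: 15 methyl 2-[(1R,3aS,7aR)-4,4,7a-trimethyloctahydro-1H-inden-1-yl]acetate
Conditions: H2 (3 atm), Pd/C, EtOAc, 23 °C
Reagents that add atoms: none
Why: Heterogeneous hydrogenation reduces both ring alkenes, and hydrogen should add to C3a from the α-face opposite the angular methyl group and the C1 chain, which sets the trans ring fusion as in the hydrogenation of Δ14 steroids and of related 4,4,7a-trimethylhydrindenes.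

Step 9
Reactants: 15 methyl 2-[(1R,3aS,7aR)-4,4,7a-trimethyloctahydro-1H-inden-1-yl]acetate; 16 {[tert-butyl(dimethyl)silyl]oxy}acetaldehyde
Product: 17 methyl 4-{[tert-butyl(dimethyl)silyl]oxy}-3-hydroxy-2-[(1R,3aS,7aR)-4,4,7a-trimethyloctahydro-1H-inden-1-yl]butanoate (mixture of diastereomers at C2 and C3)
Conditions: LDA, THF, −78 °C; then 16; H2O quench at −78 °C
Reagents that add atoms: none
Why: Aldol addition of the ester enolate to the aldehyde makes the C–C bond that becomes the trisubstituted alkene, and the two new centres are removed in step 10, so their configuration does not matter.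

Step 10
Reactants: 17 methyl 4-{[tert-butyl(dimethyl)silyl]oxy}-3-hydroxy-2-[(1R,3aS,7aR)-4,4,7a-trimethyloctahydro-1H-inden-1-yl]butanoate
Product: 19 methyl (2E)-4-{[tert-butyl(dimethyl)silyl]oxy}-2-[(1S,3aS,7aS)-4,4,7a-trimethyloctahydro-1H-inden-1-yl]but-2-enoate, via mesylate 18 (not isolated)
Conditions: MsCl, Et3N, CH2Cl2, 0 °C; then DBU, 23 °C
Reagents that add atoms: none
Why: Mesylation and E1cB elimination should give the thermodynamically preferred (E)-enoate, in which the silyloxymethyl group is trans to the ester.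

Step 11
Reactants: 19 methyl (2E)-4-{[tert-butyl(dimethyl)silyl]oxy}-2-[(1S,3aS,7aS)-4,4,7a-trimethyloctahydro-1H-inden-1-yl]but-2-enoate
Product: 20 (2E)-4-{[tert-butyl(dimethyl)silyl]oxy}-2-[(1S,3aS,7aS)-4,4,7a-trimethyloctahydro-1H-inden-1-yl]but-2-en-1-ol
Conditions: DIBAL-H (2.2 equiv), CH2Cl2, −78 °C; Rochelle salt work-up
Reagents that add atoms: none
Why: 1,2-Reduction of the conjugated ester by DIBAL-H gives the allylic alcohol with the alkene geometry unchanged.

Step 12
Reactants: 20 (2E)-4-{[tert-butyl(dimethyl)silyl]oxy}-2-[(1S,3aS,7aS)-4,4,7a-trimethyloctahydro-1H-inden-1-yl]but-2-en-1-ol; 21 4-(dimethylamino)-4-oxobutanoic acid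
Product: 22 (2E)-4-{[tert-butyl(dimethyl)silyl]oxy}-2-[(1S,3aS,7aS)-4,4,7a-trimethyloctahydro-1H-inden-1-yl]but-2-en-1-yl 4-(dimethylamino)-4-oxobutanoate
Conditions: DCC, DMAP (cat.), CH2Cl2, 0 → 23 °C
Reagents that add atoms: none
Why: Steglich esterification of the primary allylic alcohol installs the four-carbon unit of the lactone, with the amide as a second carbonyl that is much less acidic than the ester.

Step 13
Reactants: 22 (2E)-4-{[tert-butyl(dimethyl)silyl]oxy}-2-[(1S,3aS,7aS)-4,4,7a-trimethyloctahydro-1H-inden-1-yl]but-2-en-1-yl 4-(dimethylamino)-4-oxobutanoate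
Product: 25 (2S,3R)-3-({[tert-butyl(dimethyl)silyl]oxy}methyl)-2-[2-(dimethylamino)-2-oxoethyl]-4-[(1R,3aS,7aS)-4,4,7a-trimethyloctahydro-1H-inden-1-yl]pent-4-enoic acid, via ketene acetal 23 (not isolated), via silyl ester 24 (not isolated)
Conditions: LDA, TMSCl, THF, −78 °C; then 23 → 50 °C; 1 M HCl work-up
Reagents that add atoms: none
Why: In this Ireland–Claisen rearrangement kinetic deprotonation next to the ester (far more acidic than the amide) and silylation give ketene acetal 23 with the amide arm cis to the allyloxy oxygen, the chair transition state with the (E)-alkene then fixes the relative configuration of the two new centres, and attack on the alkene face away from the quaternary C7a (allylic 1,3-strain holds H-1 in the alkene plane) should set them in the sense of the target while the 1,1-disubstituted alkene appears by allylic transposition.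

Step 14
Reactants: 25 (2S,3R)-3-({[tert-butyl(dimethyl)silyl]oxy}methyl)-2-[2-(dimethylamino)-2-oxoethyl]-4-[(1R,3aS,7aS)-4,4,7a-trimethyloctahydro-1H-inden-1-yl]pent-4-enoic acid
Product: 27 (3S,4R)-4-({[tert-butyl(dimethyl)silyl]oxy}methyl)-3-(hydroxymethyl)-N,N-dimethyl-5-[(1R,3aS,7aS)-4,4,7a-trimethyloctahydro-1H-inden-1-yl]hex-5-enamide, via mixed anhydride 26 (not isolated)
Conditions: i-BuOCOCl, N-methylmorpholine, THF, −15 °C; then NaBH4, H2O, 0 °C
Reagents that add atoms: none
Why: Borohydride reduction of the mixed carbonic anhydride converts the carboxylic acid into the primary alcohol chemoselectively and leaves the tertiary amide, the silyl ether and the alkene untouched.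

Step 15
Reactants: 27 (3S,4R)-4-({[tert-butyl(dimethyl)silyl]oxy}methyl)-3-(hydroxymethyl)-N,N-dimethyl-5-[(1R,3aS,7aS)-4,4,7a-trimethyloctahydro-1H-inden-1-yl]hex-5-enamide
Product: 28 (4S)-4-{(2R)-1-hydroxy-3-[(1R,3aS,7aS)-4,4,7a-trimethyloctahydro-1H-inden-1-yl]but-3-en-2-yl}oxolan-2-one
Conditions: 1 M HCl, THF, 45 °C
Reagents that add atoms: none
Why: Acid-promoted lactonisation of the γ-hydroxy amide (5-exo-trig acyl transfer with loss of dimethylamine) runs together with cleavage of the silyl ether, and the five-membered lactone is favoured kinetically and thermodynamically over the six-membered alternative.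

Step 16
Reactants: 28 (4S)-4-{(2R)-1-hydroxy-3-[(1R,3aS,7aS)-4,4,7a-trimethyloctahydro-1H-inden-1-yl]but-3-en-2-yl}oxolan-2-one
Product: 29 (2R)-2-[(3S)-5-oxooxolan-3-yl]-3-[(1R,3aS,7aS)-4,4,7a-trimethyloctahydro-1H-inden-1-yl]but-3-en-1-yl acetate
Conditions: Ac2O, pyridine, DMAP (cat.), CH2Cl2, 0 → 23 °C
Reagents that add atoms: acetic anhydride, CC(=O)OC(C)=O
Why: Acetylation of the primary alcohol completes the target without touching any stereocentre.

**Compound list**

1 | 3-methylbutan-2-one | CC(C)C(C)=O | starting material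
2 | trimethyl[(3-methylbut-2-en-2-yl)oxy]silane | CC(C)=C(C)O[Si](C)(C)C | intermediate
3 | 2-methylcyclopent-2-en-1-one | CC1=CCCC1=O | starting material
4 | tert-butyl[(1-methoxyethenyl)oxy]dimethylsilane | COC(=C)O[Si](C)(C)C(C)(C)C | starting material
5 | trimethoxymethane (trimethyl orthoformate) | COC(OC)OC | starting material
6 | methyl 2-[(1R)-3-{[tert-butyl(dimethyl)silyl]oxy}-2-methylcyclopent-2-en-1-yl]acetate | COC(=O)C[C@H]1CCC(O[Si](C)(C)C(C)(C)C)=C1C | intermediate
7 | methyl 2-[(1R,2S)-2-(dimethoxymethyl)-2-methyl-3-oxocyclopentyl]acetate | COC(=O)C[C@H]1CCC(=O)[C@]1(C)C(OC)OC | intermediate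
8 | methyl 2-[(1R,2R)-2-(dimethoxymethyl)-2-methyl-3-{[(trifluoromethyl)sulfonyl]oxy}cyclopent-3-en-1-yl]acetate | COC(=O)C[C@H]1CC=C(OS(=O)(=O)C(F)(F)F)[C@]1(C)C(OC)OC | intermediate
9 | methyl 2-[(1R,2R)-2-formyl-2-methyl-3-{[(trifluoromethyl)sulfonyl]oxy}cyclopent-3-en-1-yl]acetate | COC(=O)C[C@H]1CC=C(OS(=O)(=O)C(F)(F)F)[C@]1(C)C=O | intermediate
10 | tributyl[(3-methylbut-2-en-2-yl)oxy]stannane | CCCC[Sn](CCCC)(CCCC)OC(C)=C(C)C | intermediate
11 | methyl 2-[(1R,2R)-2-formyl-2-methyl-3-(2-methyl-3-oxobutan-2-yl)cyclopent-3-en-1-yl]acetate | COC(=O)C[C@H]1CC=C(C(C)(C)C(C)=O)[C@]1(C)C=O | intermediate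
12 | methyl 2-[(1R,7aS)-4,4,7a-trimethyl-5-oxo-2,4,5,7a-tetrahydro-1H-inden-1-yl]acetate | COC(=O)C[C@H]1CC=C2C(C)(C)C(=O)C=C[C@]12C | intermediate
13 | methyl 2-[(1R,7aS)-4,4,7a-trimethyl-5-{2-[(4-methylphenyl)sulfonyl]hydrazinylidene}-2,4,5,7a-tetrahydro-1H-inden-1-yl]acetate | COC(=O)C[C@H]1CC=C2C(C)(C)C(=NNS(=O)(=O)c3ccc(C)cc3)C=C[C@]12C | intermediate
14 | methyl 2-[(1R,7aR)-4,4,7a-trimethyl-2,4,7,7a-tetrahydro-1H-inden-1-yl]acetate | COC(=O)C[C@H]1CC=C2C(C)(C)C=CC[C@]12C | intermediate
15 | methyl 2-[(1R,3aS,7aR)-4,4,7a-trimethyloctahydro-1H-inden-1-yl]acetate | COC(=O)C[C@H]1CC[C@H]2C(C)(C)CCC[C@]12C | intermediate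
16 | {[tert-butyl(dimethyl)silyl]oxy}acetaldehyde | CC(C)(C)[Si](C)(C)OCC=O | starting material
17 | methyl 4-{[tert-butyl(dimethyl)silyl]oxy}-3-hydroxy-2-[(1R,3aS,7aR)-4,4,7a-trimethyloctahydro-1H-inden-1-yl]butanoate (mixture at C2 and C3) | COC(=O)C(C(O)CO[Si](C)(C)C(C)(C)C)[C@H]1CC[C@H]2C(C)(C)CCC[C@]12C | intermediate
18 | methyl 4-{[tert-butyl(dimethyl)silyl]oxy}-3-[(methylsulfonyl)oxy]-2-[(1R,3aS,7aR)-4,4,7a-trimethyloctahydro-1H-inden-1-yl]butanoate (mixture at C2 and C3) | COC(=O)C(C(OS(C)(=O)=O)CO[Si](C)(C)C(C)(C)C)[C@H]1CC[C@H]2C(C)(C)CCC[C@]12C | intermediate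
19 | methyl (2E)-4-{[tert-butyl(dimethyl)silyl]oxy}-2-[(1S,3aS,7aS)-4,4,7a-trimethyloctahydro-1H-inden-1-yl]but-2-enoate | COC(=O)/C(=C/CO[Si](C)(C)C(C)(C)C)[C@H]1CC[C@H]2C(C)(C)CCC[C@]12C | intermediate
20 | (2E)-4-{[tert-butyl(dimethyl)silyl]oxy}-2-[(1S,3aS,7aS)-4,4,7a-trimethyloctahydro-1H-inden-1-yl]but-2-en-1-ol | OC/C(=C/CO[Si](C)(C)C(C)(C)C)[C@H]1CC[C@H]2C(C)(C)CCC[C@]12C | intermediate
21 | 4-(dimethylamino)-4-oxobutanoic acid | CN(C)C(=O)CCC(O)=O | starting material
22 | (2E)-4-{[tert-butyl(dimethyl)silyl]oxy}-2-[(1S,3aS,7aS)-4,4,7a-trimethyloctahydro-1H-inden-1-yl]but-2-en-1-yl 4-(dimethylamino)-4-oxobutanoate | CN(C)C(=O)CCC(=O)OC/C(=C/CO[Si](C)(C)C(C)(C)C)[C@H]1CC[C@H]2C(C)(C)CCC[C@]12C | intermediate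
23 | (3E)-4-({(2E)-4-{[tert-butyl(dimethyl)silyl]oxy}-2-[(1S,3aS,7aS)-4,4,7a-trimethyloctahydro-1H-inden-1-yl]but-2-en-1-yl}oxy)-N,N-dimethyl-4-[(trimethylsilyl)oxy]but-3-enamide | CN(C)C(=O)C/C=C(\OC/C(=C/CO[Si](C)(C)C(C)(C)C)[C@H]1CC[C@H]2C(C)(C)CCC[C@]12C)O[Si](C)(C)C | intermediate
24 | trimethylsilyl (2S,3R)-3-({[tert-butyl(dimethyl)silyl]oxy}methyl)-2-[2-(dimethylamino)-2-oxoethyl]-4-[(1R,3aS,7aS)-4,4,7a-trimethyloctahydro-1H-inden-1-yl]pent-4-enoate | C=C([C@H]1CC[C@H]2C(C)(C)CCC[C@]12C)[C@H](CO[Si](C)(C)C(C)(C)C)[C@H](CC(=O)N(C)C)C(=O)O[Si](C)(C)C | intermediate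
25 | (2S,3R)-3-({[tert-butyl(dimethyl)silyl]oxy}methyl)-2-[2-(dimethylamino)-2-oxoethyl]-4-[(1R,3aS,7aS)-4,4,7a-trimethyloctahydro-1H-inden-1-yl]pent-4-enoic acid | C=C([C@H]1CC[C@H]2C(C)(C)CCC[C@]12C)[C@H](CO[Si](C)(C)C(C)(C)C)[C@H](CC(=O)N(C)C)C(O)=O | intermediate
26 | (2S,3R)-3-({[tert-butyl(dimethyl)silyl]oxy}methyl)-2-[2-(dimethylamino)-2-oxoethyl]-4-[(1R,3aS,7aS)-4,4,7a-trimethyloctahydro-1H-inden-1-yl]pent-4-enoic 2-methylpropyl carbonic anhydride | C=C([C@H]1CC[C@H]2C(C)(C)CCC[C@]12C)[C@H](CO[Si](C)(C)C(C)(C)C)[C@H](CC(=O)N(C)C)C(=O)OC(=O)OCC(C)C | intermediate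
27 | (3S,4R)-4-({[tert-butyl(dimethyl)silyl]oxy}methyl)-3-(hydroxymethyl)-N,N-dimethyl-5-[(1R,3aS,7aS)-4,4,7a-trimethyloctahydro-1H-inden-1-yl]hex-5-enamide | C=C([C@H]1CC[C@H]2C(C)(C)CCC[C@]12C)[C@H](CO[Si](C)(C)C(C)(C)C)[C@H](CC(=O)N(C)C)CO | intermediate
28 | (4S)-4-{(2R)-1-hydroxy-3-[(1R,3aS,7aS)-4,4,7a-trimethyloctahydro-1H-inden-1-yl]but-3-en-2-yl}oxolan-2-one | C=C([C@H]1CC[C@H]2C(C)(C)CCC[C@]12C)[C@H](CO)[C@H]1COC(=O)C1 | intermediate
29 | (2R)-2-[(3S)-5-oxooxolan-3-yl]-3-[(1R,3aS,7aS)-4,4,7a-trimethyloctahydro-1H-inden-1-yl]but-3-en-1-yl acetate | C=C([C@H]1CC[C@H]2C(C)(C)CCC[C@]12C)[C@H](COC(C)=O)[C@H]1COC(=O)C1 | target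

**Step count and risks**

Total step count: 16. Longest linear sequence: 15 steps (3 to 29; step 1 prepares 2 in a side branch).

Steps most likely to fail:

1. Step 5. Reductive elimination at the congested tetrasubstituted enolate carbon may be slow, so that β-hydride elimination of the palladium enolate or loss of the triflate takes over. Enolate equilibration may also lead to a crossed aldol condensation at the methyl group before coupling, giving an acyclic (E)-enone that cannot close. The fallback sets out from 9 and returns at 15, and it makes the two bonds in separate, known steps. A Wittig reaction of 9 with the ylide from (3-methylbut-3-en-1-yl)triphenylphosphonium bromide and NaHMDS (THF, −78 °C) gives methyl 2-{(1R,2S)-2-methyl-2-[(1Z)-4-methylpenta-1,4-dien-1-yl]-3-{[(trifluoromethyl)sulfonyl]oxy}cyclopent-3-en-1-yl}acetate F1. A reductive Heck cyclisation (Pd(OAc)2, PPh3, HCO2Na, DMF, 80 °C) then closes the ring 6-exo-trig onto the 1,1-disubstituted alkene; the neopentyl alkylpalladium has no β-hydrogen and is reduced by formate to the second methyl group, which gives methyl 2-[(1R,7aS)-4,4,7a-trimethyl-2,4,5,7a-tetrahydro-1H-inden-1-yl]acetate F2. Hydrogenation of F2 under the conditions of step 8 gives 15, and steps 6 and 7 fall away.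

2. Step 13. Deprotonation may occur in part next to the amide, or the enolate geometry or the facial bias may be eroded, which would give a mixture of diastereomers at the two new centres. The fallback sets out from 20 and returns at 28. A Johnson–Claisen rearrangement of 20 with triethyl orthoacetate (propionic acid cat., xylene, 140 °C) involves no enolate geometry and gives ethyl (3R)-3-({[tert-butyl(dimethyl)silyl]oxy}methyl)-4-[(1R,3aS,7aS)-4,4,7a-trimethyloctahydro-1H-inden-1-yl]pent-4-enoate F3. Alkylation of its lithium enolate with tert-butyl bromoacetate (LDA, THF, −78 °C) gives 4-tert-butyl 1-ethyl (2S)-2-{(2R)-1-{[tert-butyl(dimethyl)silyl]oxy}-3-[(1R,3aS,7aS)-4,4,7a-trimethyloctahydro-1H-inden-1-yl]but-3-en-2-yl}butanedioate F4, with the new centre governed by 1,2-induction and the isomers separated if needed. LiBH4 reduces the ethyl ester in the presence of the tert-butyl ester to tert-butyl (3S,4R)-4-({[tert-butyl(dimethyl)silyl]oxy}methyl)-3-(hydroxymethyl)-5-[(1R,3aS,7aS)-4,4,7a-trimethyloctahydro-1H-inden-1-yl]hex-5-enoate F5. The acid conditions of step 15 then lactonise and desilylate F5 to 28.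

3. Step 2. The α-methyl group on the enone may slow catalyst turnover or lower the enantioselectivity, and a background silyl-cation pathway would give racemic material. The fallback sets out from 3, 4 and 5 and returns at 7. The same addition run with TBSOTf (5 mol %, CH2Cl2, −78 °C) gives racemic methyl 2-[3-{[tert-butyl(dimethyl)silyl]oxy}-2-methylcyclopent-2-en-1-yl]acetate F6. Orthoformate alkylation as in step 2 gives racemic methyl 2-[(1R*,2S*)-2-(dimethoxymethyl)-2-methyl-3-oxocyclopentyl]acetate F7. Preparative chromatography of F7 on a chiral stationary phase delivers 7.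

Further compounds
F1 | step 5 | methyl 2-{(1R,2S)-2-methyl-2-[(1Z)-4-methylpenta-1,4-dien-1-yl]-3-{[(trifluoromethyl)sulfonyl]oxy}cyclopent-3-en-1-yl}acetate | COC(=O)C[C@H]1CC=C(OS(=O)(=O)C(F)(F)F)[C@]1(C)/C=C\CC(C)=C
F2 | step 5 | methyl 2-[(1R,7aS)-4,4,7a-trimethyl-2,4,5,7a-tetrahydro-1H-inden-1-yl]acetate | COC(=O)C[C@H]1CC=C2C(C)(C)CC=C[C@]12C
F3 | step 13 | ethyl (3R)-3-({[tert-butyl(dimethyl)silyl]oxy}methyl)-4-[(1R,3aS,7aS)-4,4,7a-trimethyloctahydro-1H-inden-1-yl]pent-4-enoate | C=C([C@H]1CC[C@H]2C(C)(C)CCC[C@]12C)[C@H](CO[Si](C)(C)C(C)(C)C)CC(=O)OCC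
F4 | step 13 | 4-tert-butyl 1-ethyl (2S)-2-{(2R)-1-{[tert-butyl(dimethyl)silyl]oxy}-3-[(1R,3aS,7aS)-4,4,7a-trimethyloctahydro-1H-inden-1-yl]but-3-en-2-yl}butanedioate | C=C([C@H]1CC[C@H]2C(C)(C)CCC[C@]12C)[C@H](CO[Si](C)(C)C(C)(C)C)[C@H](CC(=O)OC(C)(C)C)C(=O)OCC
F5 | step 13 | tert-butyl (3S,4R)-4-({[tert-butyl(dimethyl)silyl]oxy}methyl)-3-(hydroxymethyl)-5-[(1R,3aS,7aS)-4,4,7a-trimethyloctahydro-1H-inden-1-yl]hex-5-enoate | C=C([C@H]1CC[C@H]2C(C)(C)CCC[C@]12C)[C@H](CO[Si](C)(C)C(C)(C)C)[C@H](CC(=O)OC(C)(C)C)CO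
F6 | step 2 | racemic methyl 2-[3-{[tert-butyl(dimethyl)silyl]oxy}-2-methylcyclopent-2-en-1-yl]acetate | COC(=O)C[C@H]1CCC(O[Si](C)(C)C(C)(C)C)=C1C.COC(=O)C[C@@H]1CCC(O[Si](C)(C)C(C)(C)C)=C1C
F7 | step 2 | racemic methyl 2-[(1R*,2S*)-2-(dimethoxymethyl)-2-methyl-3-oxocyclopentyl]acetate | COC(=O)C[C@H]1CCC(=O)[C@]1(C)C(OC)OC.COC(=O)C[C@@H]1CCC(=O)[C@@]1(C)C(OC)OC
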